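**Retrosynthetic overview**
- The target is read as epigallocatechin-(4β→8)-epigallocatechin 3-O-gallate-(4β→8)-epigallocatechin. The last disconnections are global O-debenzylation and the middle C4–bottom C8 bond (flavan-4-yl cation of a top–middle dimer plus penta-O-benzyl-epigallocatechin).
- Top ring B is removed at top C2 (arylzinc addition to the oxocarbenium ion of a lactol acetate), leaving a 3-benzyloxy-4-aryl-chroman-2-ol.
- The feature the strategy rests on: top C3 (oxygen-bearing) and top C4 (the diaryl methine joining top ring A to C8 of middle ring A) are adjacent and trans on top ring C. C3–C4 and O1–C2 are formed when the enamine of benzyloxyacetaldehyde adds to the o-quinone methide of top ring A and the phenol closes the lactol.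
- The o-quinone methide precursor, an o-hydroxybenzhydrol, comes from 8-lithiated silyl/benzyl-protected epigallocatechin and a protected 2,4,6-trihydroxybenzaldehyde.
- Ring order: the middle and bottom units (rings A, B, C) come intact from epigallocatechin; top ring A arrives with the aldehyde, top ring C closes in the key step, top ring B is attached next, and the bottom unit is joined last.

Key step: step 8

Remark: all three flavan units are (2R,3R) with 2,3-cis and 3,4-trans (4β) relationships; the sense of induction of the (S)-configured aminocatalyst is assigned from its usual enamine-shielding model (the antipodal catalyst would be used if the sense were opposite). Bn = benzyl, TBS = tert-butyldimethylsilyl.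

**Route**

Step 1
Reactants: 1 (−)-epigallocatechin
Product: 2 5,7,3′,4′,5′-penta-O-benzyl-(−)-epigallocatechin (2R,3R; 3-OH free)
Conditions: BnBr (5.5 equiv), K2CO3, DMF, −10 °C → rt, argon
Reagents that add atoms: benzyl bromide, BrCc1ccccc1
Why: Williamson etherification in which K2CO3 deprotonates only the five phenols, so the secondary 3-OH stays free, while low temperature and exclusion of air should limit C-benzylation, C2 epimerisation and oxidation of the pyrogallol ring.

Step 2
Reactants: 2 penta-O-benzyl-epigallocatechin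
Product: 3 3-O-TBS-5,7,3′,4′,5′-penta-O-benzyl-epigallocatechin
Conditions: TBSCl, imidazole, DMF, rt
Reagents that add atoms: tert-butyldimethylsilyl chloride, CC(C)(C)[Si](C)(C)Cl
Why: Silylation of the only free hydroxyl masks O3 of the future middle unit with a group that should survive organolithium, palladium, weak acid and BF3 at low temperature and is later removed by fluoride beside the benzyl ethers.

Step 3
Reactants: 3 3-O-TBS-penta-O-benzyl-epigallocatechin
Product: 4 8-bromo-3-O-TBS-5,7,3′,4′,5′-penta-O-benzyl-epigallocatechin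
Conditions: NBS (1.0 equiv), CH2Cl2, −78 → 0 °C
Reagents that add atoms: N-bromosuccinimide, O=C1CCC(=O)N1Br
Why: Electrophilic aromatic bromination, in which C8 is the more reactive of the two free positions of the 5,7-dibenzyloxy ring A once O3 is silylated, so one equivalent of NBS should give the 8-bromide needed for a regiodefined metalation.

Step 4
Reactants: 5 2,4,6-trihydroxybenzaldehyde
Product: 6 4,6-bis(benzyloxy)-2-hydroxybenzaldehyde
Conditions: BnBr (2.0 equiv), K2CO3, DMF, 0 °C → rt
Reagents that add atoms: benzyl bromide, BrCc1ccccc1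
Why: Williamson etherification with two equivalents of BnBr, in which the para hydroxyl and one ortho hydroxyl react and the remaining ortho hydroxyl is held back by its hydrogen bond to the formyl group.

Step 5
Reactants: 6 4,6-bis(benzyloxy)-2-hydroxybenzaldehyde
Product: 7 2-allyloxy-4,6-bis(benzyloxy)benzaldehyde
Conditions: allyl bromide, K2CO3, DMF, 50 °C
Reagents that add atoms: allyl bromide, C=CCBr
Why: Williamson etherification under more forcing conditions caps the hydrogen-bonded phenol as an allyl ether, so that no acidic proton quenches the aryllithium of step 6 and the phenol can later be freed without acid.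

Step 6
Reactants: 4 8-bromo-3-O-TBS-penta-O-benzyl-epigallocatechin; 7 2-allyloxy-4,6-bis(benzyloxy)benzaldehyde
Product: 9 [2-allyloxy-4,6-bis(benzyloxy)phenyl][3-O-TBS-penta-O-benzyl-epigallocatechin-8-yl]methanol (both carbinol epimers), via 8-lithio flavan 8 (not isolated)
Conditions: n-BuLi, THF, −78 °C; then 7, −78 → −20 °C; H2O
Reagents that add atoms: none
Why: Bromine–lithium exchange gives an aryllithium flanked by two oxygen substituents that undergoes 1,2-addition to the non-enolisable aldehyde; the new carbinol centre is uncontrolled, which does not matter because it becomes trigonal in step 8.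

Step 7
Reactants: 9 allyl-protected benzhydrol
Product: 10 [4,6-bis(benzyloxy)-2-hydroxyphenyl][3-O-TBS-penta-O-benzyl-epigallocatechin-8-yl]methanol (o-hydroxybenzhydrol, both carbinol epimers)
Conditions: Pd(PPh3)4 (5 mol %), morpholine, THF, rt
Reagents that add atoms: none
Why: Tsuji–Trost deallylation in which zerovalent palladium ionises the aryl allyl ether to a π-allyl complex that morpholine intercepts, freeing the phenol under basic conditions that leave the acid-labile benzhydrol, the silyl ether and the benzyl ethers untouched.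

Step 8
Reactants: 10 o-hydroxybenzhydrol; 11 benzyloxyacetaldehyde
Product: 14 top-unit lactol (3R,4R)-3,5,7-tris(benzyloxy)-4-[3-O-TBS-penta-O-benzyl-epigallocatechin-8-yl]chroman-2-ol (both C2 epimers), via o-quinone methide 12 (not isolated), via open-chain hydroxy aldehyde 13 (not isolated)
Conditions: (S)-2-[diphenyl(trimethylsilyloxy)methyl]pyrrolidine (20 mol %), PhCO2H (20 mol %), 11 (3 equiv), CH2Cl2, rt
Reagents that add atoms: none
Why: Benzoic acid ionises the doubly benzylic carbinol of 10, which carries three oxygen substituents on each ring, to the o-quinone methide 12 of top ring A (in equilibrium with its O-protonated diarylmethylium form), the catalyst condenses with 11 to the E-enamine, and the enamine carbon adds to the exocyclic methide carbon with rearomatisation of ring A to form top C3–C4; hydrolysis of the iminium ion gives aldehyde 13 and returns the amine. The closest known reaction type is the diarylprolinol silyl ether/acid-catalysed formal [4+2] annulation of o-hydroxybenzhydrols with enolisable aldehydes by way of in situ o-quinone methides, which gives trans-3,4-disubstituted chroman-2-ols; the aldehyde and the substrate are new, the reaction type is not. Top ring C then closes by 6-exo-trig addition of the phenol oxygen to the aldehyde carbonyl (hemiacetal bond O1–C2), so the annulation is a stepwise conjugate addition–lactolisation and C2 is left as both epimers. C3 is set by the catalyst: the diphenyl(silyloxy)methyl group of the (S)-pyrrolidine shields one enamine face and the methide enters on the open face, which places the benzyloxy group as required for 3R; C4 (R) is set in the same bond formation by the relative topicity known from enamine additions to nitroalkenes (syn adduct), which here corresponds to the 3,4-trans lactol with the middle-unit aryl group β. The step needs ionisation of the carbinol alone and C-alkylation at the methide carbon only: the hexaoxygenated diarylmethyl system should ionise under a weak carboxylic acid that leaves the silyl ether, the benzyl ethers and middle ring C untouched, the stabilised cation should be too weak an electrophile for the free ring A positions yet react with the strongly nucleophilic enamine, and rearomatisation makes the 1,4-addition irreversible.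

Step 9
Reactants: 14 top-unit lactol
Product: 15 2-O-acetyl lactol (chroman-2-yl acetate, both C2 epimers)
Conditions: Ac2O, pyridine, DMAP (cat.), CH2Cl2, 0 °C → rt
Reagents that add atoms: acetic anhydride, CC(=O)OC(C)=O
Why: Acylation of the anomeric hydroxyl, the only free OH, turns C2 into an acetal carbon with a leaving group for the arylation without touching C3 or C4.

Step 10
Reactants: 16 5-bromo-1,2,3-trimethoxybenzene
Product: 17 5-bromobenzene-1,2,3-triol
Conditions: BBr3, CH2Cl2, −78 °C → rt; then H2O
Reagents that add atoms: none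
Why: Lewis-acid cleavage of the three aryl methyl ethers by BBr3, to which the aryl bromide is inert, frees the triol for exchange of the protecting groups to benzyl.

Step 11
Reactants: 17 5-bromobenzene-1,2,3-triol
Product: 18 5-bromo-1,2,3-tris(benzyloxy)benzene
Conditions: BnBr (3.3 equiv), K2CO3, DMF, 60 °C, argon
Reagents that add atoms: benzyl bromide, BrCc1ccccc1
Why: Williamson etherification of all three phenols gives the ring B precursor with the protecting group used throughout the route.

Step 12
Reactants: 15 lactol acetate; 18 5-bromo-1,2,3-tris(benzyloxy)benzene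
Product: 21 protected dimer 3,5,7,3′,4′,5′-hexa-O-benzyl-epigallocatechin-(4β→8)-[3-O-TBS-5,7,3′,4′,5′-penta-O-benzyl-epigallocatechin] (top unit 2R,3R,4R), via 3,4,5-tris(benzyloxy)phenyllithium 19 (not isolated), via 3,4,5-tris(benzyloxy)phenylzinc bromide 20 (not isolated)
Conditions: 18 (3 equiv), n-BuLi, THF, −78 °C; ZnBr2, → 0 °C; then 15, BF3·OEt2, CH2Cl2, −78 → −30 °C
Reagents that add atoms: none
Why: BF3·OEt2 ionises the anomeric acetate to the chroman-2-yl oxocarbenium ion, which the arylzinc bromide captures in a C-glycosylation-type arylation; the aryl group should enter on the α-face along the pseudoaxial trajectory, anti to the C4 aryl group (a syn approach would be 1,3-diaxial to the whole middle unit) and cis to the pseudoequatorial 3-OBn as is usual for oxocarbenium ions with an adjacent alkoxy group, which sets top C2 as R (2,3-cis, 2,4-trans).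

Step 13
Reactants: 21 protected dimer (3-O-TBS on the middle unit)
Product: 22 dimer with free 3-OH on the middle unit
Conditions: TBAF, THF, rt → 40 °C
Reagents that add atoms: none
Why: Fluoride-induced desilylation frees O3 of the middle unit, the benzyl ethers and the benzylic C–O bonds of both pyran rings being inert to TBAF.

Step 14
Reactants: 22 dimer with free middle 3-OH
Product: 23 dimer with a 4β-(2-ethoxyethoxy) group on the middle unit (3,4-trans)
Conditions: DDQ (1.5 equiv), 2-ethoxyethanol (5 equiv), CH2Cl2, rt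
Reagents that add atoms: 2-ethoxyethanol, CCOCCO
Why: Benzylic oxidation in which DDQ abstracts hydride from the middle C4 methylene, whose axial C–H is aligned with the electron-rich ring A, and the alcohol traps the cation trans to the axial 3-OH; the top C4–H is tertiary, flanked by four ortho substituents and held quasi-equatorial in the plane of its ring A, so it should not be abstracted.

Step 15
Reactants: 23 4β-(2-ethoxyethoxy) dimer; 24 3,4,5-tris(benzyloxy)benzoic acid
Product: 25 4β-(2-ethoxyethoxy) dimer carrying the 3-O-[3,4,5-tris(benzyloxy)benzoyl] ester on the middle unit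
Conditions: DCC, DMAP, CH2Cl2, rt
Reagents that add atoms: none
Why: Steglich esterification, in which DCC activates the acid and DMAP transfers the acyl group to the hindered axial 3-OH under basic conditions that leave the acid-labile 4-alkoxy group intact.

Step 16
Reactants: 25 galloylated 4-alkoxy dimer; 2 penta-O-benzyl-epigallocatechin (4 equiv, excess recovered)
Product: 26 protected trimer (nineteen benzyl ethers, bottom 3-OH free, both interflavan bonds 4β→8)
Conditions: TMSOTf, CH2Cl2, −78 → −40 °C
Reagents that add atoms: none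
Why: Friedel–Crafts-type interflavan coupling in which TMSOTf ionises the 4-alkoxy group, the 3-O-acyl carbonyl bridges the α-face of the flavan-4-yl cation as a cis-fused acyloxonium ion, and C8 of 2 (the more nucleophilic position of its ring A) attacks from the β-face, setting middle C4 as 4β (3,4-trans), while the excess of 2 suppresses self-condensation.

Step 17
Reactants: 26 protected trimer
Product: 27 target, epigallocatechin-(4β→8)-epigallocatechin 3-O-gallate-(4β→8)-epigallocatechin
Conditions: H2 (1 atm), Pd(OH)2/C, THF/MeOH/H2O, rt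
Reagents that add atoms: none
Why: Hydrogenolysis cleaves all nineteen benzyl ethers (eighteen aryl, one alkyl) while the galloyl ester, the pyran C–O bonds and the interflavan bonds should survive at ambient temperature and pressure, and no stereocentre is touched.

**Compound list**
1 | (−)-epigallocatechin | O[C@@H]1Cc2c(O)cc(O)cc2O[C@@H]1c1cc(O)c(O)c(O)c1 | starting material
2 | 5,7,3′,4′,5′-penta-O-benzyl-(−)-epigallocatechin | O[C@@H]1Cc2c(OCc3ccccc3)cc(OCc3ccccc3)cc2O[C@@H]1c1cc(OCc2ccccc2)c(OCc2ccccc2)c(OCc2ccccc2)c1 | intermediate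
3 | 3-O-TBS-penta-O-benzyl-epigallocatechin | CC(C)(C)[Si](C)(C)O[C@@H]1Cc2c(OCc3ccccc3)cc(OCc3ccccc3)cc2O[C@@H]1c1cc(OCc2ccccc2)c(OCc2ccccc2)c(OCc2ccccc2)c1 | intermediate
4 | 8-bromo-3-O-TBS-penta-O-benzyl-epigallocatechin | CC(C)(C)[Si](C)(C)O[C@@H]1Cc2c(OCc3ccccc3)cc(OCc3ccccc3)c(Br)c2O[C@@H]1c1cc(OCc2ccccc2)c(OCc2ccccc2)c(OCc2ccccc2)c1 | intermediate
5 | 2,4,6-trihydroxybenzaldehyde | O=Cc1c(O)cc(O)cc1O | starting material
6 | 4,6-bis(benzyloxy)-2-hydroxybenzaldehyde | O=Cc1c(O)cc(OCc2ccccc2)cc1OCc1ccccc1 | intermediate
7 | 2-allyloxy-4,6-bis(benzyloxy)benzaldehyde | O=Cc1c(OCC=C)cc(OCc2ccccc2)cc1OCc1ccccc1 | intermediate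
8 | 8-lithio-3-O-TBS-penta-O-benzyl-epigallocatechin | [Li]c1c(OCc2ccccc2)cc(OCc2ccccc2)c2c1O[C@H](c1cc(OCc3ccccc3)c(OCc3ccccc3)c(OCc3ccccc3)c1)[C@H](O[Si](C)(C)C(C)(C)C)C2 | intermediate (not isolated)
9 | allyl-protected benzhydrol (carbinol epimers) | OC(c1c(OCC=C)cc(OCc2ccccc2)cc1OCc1ccccc1)c1c(OCc2ccccc2)cc(OCc2ccccc2)c2c1O[C@H](c1cc(OCc3ccccc3)c(OCc3ccccc3)c(OCc3ccccc3)c1)[C@H](O[Si](C)(C)C(C)(C)C)C2 | intermediate
10 | o-hydroxybenzhydrol, key-step precursor (carbinol epimers) | OC(c1c(O)cc(OCc2ccccc2)cc1OCc1ccccc1)c1c(OCc2ccccc2)cc(OCc2ccccc2)c2c1O[C@H](c1cc(OCc3ccccc3)c(OCc3ccccc3)c(OCc3ccccc3)c1)[C@H](O[Si](C)(C)C(C)(C)C)C2 | intermediate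
11 | benzyloxyacetaldehyde | O=CCOCc1ccccc1 | starting material
12 | o-quinone methide, 3,5-bis(benzyloxy)-6-[(flavan-8-yl)methylidene]cyclohexa-2,4-dien-1-one | O=C1C=C(OCc2ccccc2)C=C(OCc2ccccc2)C1=Cc1c(OCc2ccccc2)cc(OCc2ccccc2)c2c1O[C@H](c1cc(OCc3ccccc3)c(OCc3ccccc3)c(OCc3ccccc3)c1)[C@H](O[Si](C)(C)C(C)(C)C)C2 | intermediate (not isolated)
13 | (2R,3R)-2-benzyloxy-3-[4,6-bis(benzyloxy)-2-hydroxyphenyl]-3-(flavan-8-yl)propanal | O=C[C@H](OCc1ccccc1)[C@H](c1c(O)cc(OCc2ccccc2)cc1OCc1ccccc1)c1c(OCc2ccccc2)cc(OCc2ccccc2)c2c1O[C@H](c1cc(OCc3ccccc3)c(OCc3ccccc3)c(OCc3ccccc3)c1)[C@H](O[Si](C)(C)C(C)(C)C)C2 | intermediate (not isolated)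
14 | top-unit lactol (3R,4R; C2 epimers) on C8 of the protected middle unit, key-step product | CC(C)(C)[Si](C)(C)O[C@@H]1Cc2c(OCc3ccccc3)cc(OCc3ccccc3)c([C@H]3c4c(OCc5ccccc5)cc(OCc5ccccc5)cc4OC(O)[C@@H]3OCc3ccccc3)c2O[C@@H]1c1cc(OCc2ccccc2)c(OCc2ccccc2)c(OCc2ccccc2)c1 | intermediate
15 | lactol acetate (C2 epimers) | CC(C)(C)[Si](C)(C)O[C@@H]1Cc2c(OCc3ccccc3)cc(OCc3ccccc3)c([C@H]3c4c(OCc5ccccc5)cc(OCc5ccccc5)cc4OC(OC(C)=O)[C@@H]3OCc3ccccc3)c2O[C@@H]1c1cc(OCc2ccccc2)c(OCc2ccccc2)c(OCc2ccccc2)c1 | intermediate
16 | 5-bromo-1,2,3-trimethoxybenzene | COc1cc(Br)cc(OC)c1OC | starting material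
17 | 5-bromobenzene-1,2,3-triol | Oc1cc(Br)cc(O)c1O | intermediate
18 | 5-bromo-1,2,3-tris(benzyloxy)benzene | Brc1cc(OCc2ccccc2)c(OCc2ccccc2)c(OCc2ccccc2)c1 | intermediate
19 | 3,4,5-tris(benzyloxy)phenyllithium | [Li]c1cc(OCc2ccccc2)c(OCc2ccccc2)c(OCc2ccccc2)c1 | intermediate (not isolated)
20 | 3,4,5-tris(benzyloxy)phenylzinc bromide | Br[Zn]c1cc(OCc2ccccc2)c(OCc2ccccc2)c(OCc2ccccc2)c1 | intermediate (not isolated)
21 | protected top–middle dimer, middle 3-O-TBS | CC(C)(C)[Si](C)(C)O[C@@H]1Cc2c(OCc3ccccc3)cc(OCc3ccccc3)c([C@H]3c4c(OCc5ccccc5)cc(OCc5ccccc5)cc4O[C@H](c4cc(OCc5ccccc5)c(OCc5ccccc5)c(OCc5ccccc5)c4)[C@@H]3OCc3ccccc3)c2O[C@@H]1c1cc(OCc2ccccc2)c(OCc2ccccc2)c(OCc2ccccc2)c1 | intermediate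
22 | top–middle dimer, middle 3-OH free | O[C@@H]1Cc2c(OCc3ccccc3)cc(OCc3ccccc3)c([C@H]3c4c(OCc5ccccc5)cc(OCc5ccccc5)cc4O[C@H](c4cc(OCc5ccccc5)c(OCc5ccccc5)c(OCc5ccccc5)c4)[C@@H]3OCc3ccccc3)c2O[C@@H]1c1cc(OCc2ccccc2)c(OCc2ccccc2)c(OCc2ccccc2)c1 | intermediate
23 | dimer with middle 4β-(2-ethoxyethoxy) group, 3-OH free | O[C@@H]1[C@@H](OCCOCC)c2c(OCc3ccccc3)cc(OCc3ccccc3)c([C@H]3c4c(OCc5ccccc5)cc(OCc5ccccc5)cc4O[C@H](c4cc(OCc5ccccc5)c(OCc5ccccc5)c(OCc5ccccc5)c4)[C@@H]3OCc3ccccc3)c2O[C@@H]1c1cc(OCc2ccccc2)c(OCc2ccccc2)c(OCc2ccccc2)c1 | intermediate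
24 | 3,4,5-tris(benzyloxy)benzoic acid | OC(=O)c1cc(OCc2ccccc2)c(OCc2ccccc2)c(OCc2ccccc2)c1 | starting material
25 | galloylated 4β-(2-ethoxyethoxy) dimer | O=C(O[C@@H]1[C@@H](OCCOCC)c2c(OCc3ccccc3)cc(OCc3ccccc3)c([C@H]3c4c(OCc5ccccc5)cc(OCc5ccccc5)cc4O[C@H](c4cc(OCc5ccccc5)c(OCc5ccccc5)c(OCc5ccccc5)c4)[C@@H]3OCc3ccccc3)c2O[C@@H]1c1cc(OCc2ccccc2)c(OCc2ccccc2)c(OCc2ccccc2)c1)c1cc(OCc2ccccc2)c(OCc2ccccc2)c(OCc2ccccc2)c1 | intermediate
26 | protected trimer (nineteen benzyl ethers, bottom 3-OH free) | O=C(O[C@@H]1[C@@H](c2c(OCc4ccccc4)cc(OCc4ccccc4)c3c2O[C@H](c2cc(OCc4ccccc4)c(OCc4ccccc4)c(OCc4ccccc4)c2)[C@H](O)C3)c2c(OCc3ccccc3)cc(OCc3ccccc3)c([C@H]3c4c(OCc5ccccc5)cc(OCc5ccccc5)cc4O[C@H](c4cc(OCc5ccccc5)c(OCc5ccccc5)c(OCc5ccccc5)c4)[C@@H]3OCc3ccccc3)c2O[C@@H]1c1cc(OCc2ccccc2)c(OCc2ccccc2)c(OCc2ccccc2)c1)c1cc(OCc2ccccc2)c(OCc2ccccc2)c(OCc2ccccc2)c1 | intermediate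
27 | epigallocatechin-(4β→8)-epigallocatechin 3-O-gallate-(4β→8)-epigallocatechin | O=C(O[C@@H]1[C@@H](c2c(O)cc(O)c3c2O[C@H](c2cc(O)c(O)c(O)c2)[C@H](O)C3)c2c(O)cc(O)c([C@H]3c4c(O)cc(O)cc4O[C@H](c4cc(O)c(O)c(O)c4)[C@@H]3O)c2O[C@@H]1c1cc(O)c(O)c(O)c1)c1cc(O)c(O)c(O)c1 | target

**Step count and risks**

Total step count: 17. Longest linear sequence: 13 steps (steps 1, 2, 3, 6, 7, 8, 9, 12, 13, 14, 15, 16, 17).

Steps most likely to fail:

1. Step 8. The enamine may add too slowly to the methide carbon, which is flanked by two ortho substituents on each aryl group, so that the ionised carbinol is consumed by self-condensation through free ring A positions or the aldehyde is lost to self-aldolisation. The chiral middle unit may also erode the facial selectivity imposed by the catalyst. Fallback, setting out from 10 and 11: 11 would be converted with TMSCl, Et3N and NaI in MeCN into the silyl enol ether (Z)-2-benzyloxy-1-(trimethylsilyloxy)ethene F1. F1 would then be added to 10 in CH2Cl2 at −78 °C with catalytic Sc(OTf)3, a Mukaiyama–Michael addition of an enol silane to the o-quinone methide 12 or its cation. Aqueous work-up gives aldehyde 13, which closes to lactol 14, where the route is rejoined. Catalyst control is given up: the 3,4-trans lactols of both top-unit series are expected, they are diastereomers through the middle unit, and they would be separated by chromatography at 14 or at 15.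

2. Step 12. Capture of the oxocarbenium ion by the arylzinc reagent may be slower than Friedel–Crafts attack by free ring A positions of a second molecule or than loss of H3 to a 4H-chromene, and facial selectivity at C2 may be poor.

3. Step 16. The cation of the dimeric electrophile may be intercepted by the free C6 and C8 positions of the top unit of another electrophile molecule (self-condensation), or the bottom unit may react through C6. Fallback, setting out from 25: the 2-ethoxyethoxy group would be exchanged with excess benzyl mercaptan and BF3·OEt2 in CH2Cl2 at −78 °C, where the thiol outcompetes arene nucleophiles, to give the 4β-benzylthio ether F2. F2 would then be activated with the thiophilic salt AgBF4 in THF at 0 °C in the presence of 2. The cation is then released slowly under nearly neutral conditions beside an excess of nucleophile, with the same acyloxonium control of the 4β configuration, and the route is rejoined at 26.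

**Further compounds**
F1 | step 8 | (Z)-2-benzyloxy-1-(trimethylsilyloxy)ethene | C[Si](C)(C)O/C=C\OCc1ccccc1
F2 | step 16 | galloylated dimer with a 4β-benzylthio group on the middle unit | O=C(O[C@@H]1[C@@H](SCc2ccccc2)c2c(OCc3ccccc3)cc(OCc3ccccc3)c([C@H]3c4c(OCc5ccccc5)cc(OCc5ccccc5)cc4O[C@H](c4cc(OCc5ccccc5)c(OCc5ccccc5)c(OCc5ccccc5)c4)[C@@H]3OCc3ccccc3)c2O[C@@H]1c1cc(OCc2ccccc2)c(OCc2ccccc2)c(OCc2ccccc2)c1)c1cc(OCc2ccccc2)c(OCc2ccccc2)c(OCc2ccccc2)c1
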